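**Retrosynthetic overview**

- Ring numbering: C1 (acetoxy carbon), C2, C3=C4 (methyl on C4), C5 (carries C7H2–O–aryl), C6 (gem-dimethyl). The plan rests on the lone ring alkene C3=C4 with C2 and C5 on either side of it, the retron of a [4+2] cycloaddition that forms C1–C2 and C5–C6.
- Last disconnection: the C7–O aryl ether, made by Mitsunobu coupling with umbelliferone, so the coumarin bicycle enters intact at the end.
- Before that, one C6 methyl is traced back to a formyl group (tosylhydrazone reduction). C6 then becomes the methyl/formyl α-carbon of a methacrolein-type dienophile and C1–OAc its β-carbon.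
- Cycloaddition partners: the TBS ether of (2E)-3-methylpenta-2,4-dien-1-ol (C2–C5 and C7) and (E)-3-acetoxy-2-methylacrolein (C1, C6), joined under a chiral cationic oxazaborolidine. The cyclohexene is the only ring formed in the route.
- Each partner is made in two steps, from commercial (E)-3-methylpent-2-en-4-yn-1-ol and from 3-ethoxy-2-methylacrolein.

Key step: step 5

Assumption: the commercial enynol and ethoxy enal are taken as the pure E isomers, and the catalyst antipode in step 5 is assigned by analogy with the facial sense known for 2-substituted acroleins.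

**Route**

Step 1
Reactants: 1 (E)-3-methylpent-2-en-4-yn-1-ol
Product: 2 tert-butyldimethyl{[(E)-3-methylpent-2-en-4-yn-1-yl]oxy}silane
Conditions: TBSCl, imidazole, CH2Cl2, 0 °C → rt
Reagents that add atoms: tert-butyldimethylsilyl chloride, CC(C)(C)[Si](C)(C)Cl
Why: Imidazole-promoted silylation of the primary allylic alcohol leaves the terminal alkyne and the alkene geometry untouched and makes the C6 unit non-volatile for the next step.

Step 2
Reactants: 2 tert-butyldimethyl{[(E)-3-methylpent-2-en-4-yn-1-yl]oxy}silane
Product: 3 tert-butyldimethyl{[(2E)-3-methylpenta-2,4-dien-1-yl]oxy}silane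
Conditions: H2 (1 atm), Lindlar catalyst, quinoline, hexane, rt, stopped after 1 equiv H2
Reagents that add atoms: none
Why: Lindlar semihydrogenation should stop at the vinyl group because the terminal alkyne binds the poisoned palladium more strongly than the diene that forms, and the E trisubstituted alkene is not touched.

Step 3
Reactants: 4 (E)-3-ethoxy-2-methylprop-2-enal
Product: 5 sodium (E)-2-methyl-3-oxoprop-1-en-1-olate
Conditions: NaOH (1.0 equiv), H2O, rt; evaporate, dry in vacuo
Reagents that add atoms: sodium hydroxide, [Na+].[OH-]
Why: Saponification of the vinylogous ester by addition–elimination of hydroxide at the β-carbon should give the delocalised methylmalonaldehyde enolate, isolated as its dry sodium salt.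

Step 4
Reactants: 5 sodium (E)-2-methyl-3-oxoprop-1-en-1-olate
Product: 6 (E)-3-acetoxy-2-methylprop-2-enal
Conditions: AcCl (1.05 equiv), CH2Cl2 (suspension), 0 °C → rt; filter, distil
Reagents that add atoms: acetyl chloride, CC(=O)Cl
Why: O-acylation of a malonaldehyde enolate with an acid chloride (the way 3-acyloxyacroleins are made) should give the enol acetate with acetoxy anti to formyl, the extended and thermodynamically preferred E form, and any Z isomer would be removed on purification.

Step 5
Reactants: 3 tert-butyldimethyl{[(2E)-3-methylpenta-2,4-dien-1-yl]oxy}silane (1.5 equiv); 6 (E)-3-acetoxy-2-methylprop-2-enal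
Product: 7 (1R,5R,6R)-5-{[(tert-butyldimethylsilyl)oxy]methyl}-6-formyl-4,6-dimethylcyclohex-3-en-1-yl acetate
Conditions: (S)-o-tolyl oxazaborolidine from diphenylprolinol (20 mol %), Tf2NH (17 mol %), CH2Cl2, −78 → −20 °C; Et3N quench
Reagents that add atoms: none
Why: Proposed new method: the boron-bound s-trans enal 6, held by a formyl C–H···O contact to the ring oxygen with one face covered by the neighbouring phenyl group, should add to the s-cis diene 3 in a concerted but asynchronous [4+2] cycloaddition, its β-carbon bonding first to the unsubstituted diene terminus (C1–C2) and its α-carbon then to the substituted terminus (C5–C6); the closest known reaction type is the cationic oxazaborolidine-catalysed Diels–Alder reaction of 2-methylacrolein, 2-bromoacrolein and related α-substituted enals with acyclic dienes, whereas a β-acyloxy-α-methyl enal with a 1,2-dialkyl diene has not been shown. The cyclohexene ring closes by intermolecular suprafacial–suprafacial cycloaddition, which fixes the alkene at C3=C4. C1 and C6 are related by the E geometry of 6 (acetoxy trans to formyl), C5 is related to C6 by the endo orientation of the Lewis-acid-bound formyl group over the E diene (formyl cis to the silyloxymethyl arm, hence acetoxy trans to that arm), and the absolute sense comes from the catalyst, for which the (S) antipode is predicted and the (R) antipode is equally available should the sense prove reversed. The step needs ortho regiochemistry, formyl-endo topology and one enal face: the 1-substituent of the diene and the steric preference for first bond formation at its CH2 terminus should outweigh the opposing pull of the C4 methyl group, an acyclic diene lacks the ring methylene that drives α-methyl enals to formyl-exo addition, and the catalyst supplies the facial bias. The acetoxy group lowers the reactivity of the enal, which is why the triflimide-activated catalyst, a raised loading and a temperature ramp are specified, and because C6 is quaternary the β-acetoxy aldehyde formed cannot eliminate acetic acid.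

Step 6
Reactants: 7 (1R,5R,6R)-5-{[(tert-butyldimethylsilyl)oxy]methyl}-6-formyl-4,6-dimethylcyclohex-3-en-1-yl acetate
Product: 8 (1R,5R,6S)-5-{[(tert-butyldimethylsilyl)oxy]methyl}-4,6-dimethyl-6-[(E)-(2-tosylhydrazinylidene)methyl]cyclohex-3-en-1-yl acetate
Conditions: TsNHNH2 (1.1 equiv), THF, 4 Å MS, rt → 40 °C
Reagents that add atoms: 4-methylbenzenesulfonohydrazide, Cc1ccc(cc1)S(=O)(=O)NN
Why: Tosylhydrazone formation on a non-enolisable aldehyde should proceed without acid, and the quaternary C6 can neither epimerise nor lose the β-acetoxy group (the CIP label at C6 changes only because the substituent priorities change).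

Step 7
Reactants: 8 (1R,5R,6S)-5-{[(tert-butyldimethylsilyl)oxy]methyl}-4,6-dimethyl-6-[(E)-(2-tosylhydrazinylidene)methyl]cyclohex-3-en-1-yl acetate
Product: 11 (1R,5R)-5-{[(tert-butyldimethylsilyl)oxy]methyl}-4,6,6-trimethylcyclohex-3-en-1-yl acetate, via N-boryl hydrazide 9 (not isolated), via alkyl diazene 10 (not isolated)
Conditions: catecholborane (2 equiv), CHCl3, 0 °C → rt; then NaOAc·3H2O, reflux
Reagents that add atoms: none
Why: Catecholborane reduction of the tosylhydrazone (hydroboration of C=N, acetate-induced loss of sulfinate to the diazene, then loss of N2) should turn the formyl group into the second C6 methyl group under conditions that spare the acetate, the silyl ether and the trisubstituted alkene, and C6 ceases to be a stereocentre.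

Step 8
Reactants: 11 (1R,5R)-5-{[(tert-butyldimethylsilyl)oxy]methyl}-4,6,6-trimethylcyclohex-3-en-1-yl acetate
Product: 12 (1R,5R)-5-(hydroxymethyl)-4,6,6-trimethylcyclohex-3-en-1-yl acetate
Conditions: HF·pyridine, THF–pyridine, 0 °C → rt
Reagents that add atoms: none
Why: Fluoride-driven desilylation of the primary TBS ether under weakly acidic buffered conditions should free C7–OH without base, so the C1 acetate is neither cleaved nor migrated.

Step 9
Reactants: 12 (1R,5R)-5-(hydroxymethyl)-4,6,6-trimethylcyclohex-3-en-1-yl acetate; 13 umbelliferone (7-hydroxy-2H-chromen-2-one)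
Product: 14 (1R,5R)-4,6,6-trimethyl-5-{[(2-oxo-2H-chromen-7-yl)oxy]methyl}cyclohex-3-en-1-yl acetate
Conditions: PPh3, DIAD, THF, 0 °C → rt
Reagents that add atoms: none
Why: In this Mitsunobu etherification the acidic 7-hydroxycoumarin should protonate the betaine and its phenoxide displace the oxyphosphonium group at primary C7, with no stereocentre involved and the acetate and lactone untouched.

**Compound list**

1 | (E)-3-methylpent-2-en-4-yn-1-ol | C#C/C(C)=C/CO | starting material
2 | tert-butyldimethyl{[(E)-3-methylpent-2-en-4-yn-1-yl]oxy}silane | C#C/C(C)=C/CO[Si](C)(C)C(C)(C)C | intermediate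
3 | tert-butyldimethyl{[(2E)-3-methylpenta-2,4-dien-1-yl]oxy}silane | C=C/C(C)=C/CO[Si](C)(C)C(C)(C)C | intermediate
4 | (E)-3-ethoxy-2-methylprop-2-enal | CCO/C=C(C)/C=O | starting material
5 | sodium (E)-2-methyl-3-oxoprop-1-en-1-olate | [Na+].[O-]/C=C(C)/C=O | intermediate
6 | (E)-3-acetoxy-2-methylprop-2-enal | CC(=O)O/C=C(C)/C=O | intermediate
7 | (1R,5R,6R)-5-{[(tert-butyldimethylsilyl)oxy]methyl}-6-formyl-4,6-dimethylcyclohex-3-en-1-yl acetate | CC(=O)O[C@@H]1CC=C(C)[C@@H](CO[Si](C)(C)C(C)(C)C)[C@@]1(C)C=O | intermediate
8 | (1R,5R,6S)-5-{[(tert-butyldimethylsilyl)oxy]methyl}-4,6-dimethyl-6-[(E)-(2-tosylhydrazinylidene)methyl]cyclohex-3-en-1-yl acetate | CC(=O)O[C@@H]1CC=C(C)[C@@H](CO[Si](C)(C)C(C)(C)C)[C@@]1(C)/C=N/NS(=O)(=O)c1ccc(C)cc1 | intermediate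
9 | N-boryl hydrazide: (1R,5R,6S)-6-{[1-(1,3,2-benzodioxaborol-2-yl)-2-tosylhydrazinyl]methyl}-5-{[(tert-butyldimethylsilyl)oxy]methyl}-4,6-dimethylcyclohex-3-en-1-yl acetate, formed in the flask | CC(=O)O[C@@H]1CC=C(C)[C@@H](CO[Si](C)(C)C(C)(C)C)[C@@]1(C)CN(B2Oc3ccccc3O2)NS(=O)(=O)c1ccc(C)cc1 | intermediate
10 | alkyl diazene: (1R,5R,6S)-5-{[(tert-butyldimethylsilyl)oxy]methyl}-6-(diazenylmethyl)-4,6-dimethylcyclohex-3-en-1-yl acetate, formed in the flask | CC(=O)O[C@@H]1CC=C(C)[C@@H](CO[Si](C)(C)C(C)(C)C)[C@@]1(C)CN=N | intermediate
11 | (1R,5R)-5-{[(tert-butyldimethylsilyl)oxy]methyl}-4,6,6-trimethylcyclohex-3-en-1-yl acetate | CC(=O)O[C@@H]1CC=C(C)[C@@H](CO[Si](C)(C)C(C)(C)C)C1(C)C | intermediate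
12 | (1R,5R)-5-(hydroxymethyl)-4,6,6-trimethylcyclohex-3-en-1-yl acetate | CC(=O)O[C@@H]1CC=C(C)[C@@H](CO)C1(C)C | intermediate
13 | umbelliferone (7-hydroxy-2H-chromen-2-one) | O=c1ccc2ccc(O)cc2o1 | starting material
14 | (1R,5R)-4,6,6-trimethyl-5-{[(2-oxo-2H-chromen-7-yl)oxy]methyl}cyclohex-3-en-1-yl acetate | CC(=O)O[C@@H]1CC=C(C)[C@@H](COc2ccc3ccc(=O)oc3c2)C1(C)C | target

**Step count**

Total steps: 9. Longest linear sequence: 7 (steps 1, 2, 5, 6, 7, 8, 9 from compound 1).

**Steps most likely to fail**

1. Step 5 (proposed new method). The donor-substituted enal may be activated too weakly, so that turnover is slow while the cationic catalyst ionises or desilylates the allylic silyl ether. Selectivity may also erode through bonding of C6 to the CH2 terminus of the diene, through formyl-exo approach, or through poor discrimination of the enal faces. The fallback uses known chemistry and moves the source of enantiopurity from the catalyst to a resolution. It sets out from 3 and 6, which are combined in a Diels–Alder reaction promoted by the achiral Lewis acid Me2AlCl (CH2Cl2, −78 → −20 °C) to give the racemic adduct, that is 7 together with the enantiomer of 7 F1. The mixture is condensed with (1R,2R)-N,N'-dimethyl-1,2-diphenylethane-1,2-diamine (Et2O, 4 Å MS, rt) to give two diastereomeric imidazolidines, the aminal of 7 F2 and the aminal of the enantiomer F3, which are separated by chromatography or crystallisation. Mild two-phase acid hydrolysis of F2 (dilute aqueous acid, Et2O, 0 °C) should return enantiopure 7, where the route is rejoined.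

2. Step 7. Hydride transfer to the neopentyl C=N unit next to two substituted carbons may be incomplete, or the borane may begin to attack the ring alkene before the diazene has formed and lost nitrogen. The fallback sets out from 7 and replaces the hydrazone pathway by thioacetal desulfurisation. The aldehyde is converted with ethane-1,2-dithiol and Zn(OTf)2 in CH2Cl2 into the dithiolane F4. Raney nickel, deactivated by refluxing in acetone and then used in EtOH, should remove sulfur and leave the C6 methyl group, coming back to the route at 11.

3. Step 9. Displacement at the oxyphosphonium carbon C7 may be slow, because C7 is β-branched and sits next to the quaternary C6, so that alkylation of the hydrazinedicarboxylate or elimination competes. The fallback sets out from 12 and separates activation from substitution. Tf2O and 2,6-lutidine in CH2Cl2 at −78 °C should give the triflate F5. This is treated at 0 °C → rt in MeCN with the caesium salt of 13 (13, Cs2CO3), a Williamson etherification that comes back to the route at 14.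

Further compounds
F1 | step 5 | (1S,5S,6S)-5-{[(tert-butyldimethylsilyl)oxy]methyl}-6-formyl-4,6-dimethylcyclohex-3-en-1-yl acetate (enantiomer of 7) | CC(=O)O[C@H]1CC=C(C)[C@H](CO[Si](C)(C)C(C)(C)C)[C@]1(C)C=O
F2 | step 5 | aminal of 7: (1R,5R,6S)-5-{[(tert-butyldimethylsilyl)oxy]methyl}-6-[(4R,5R)-1,3-dimethyl-4,5-diphenylimidazolidin-2-yl]-4,6-dimethylcyclohex-3-en-1-yl acetate | CC(=O)O[C@@H]1CC=C(C)[C@@H](CO[Si](C)(C)C(C)(C)C)[C@@]1(C)C1N(C)[C@H](c2ccccc2)[C@@H](c2ccccc2)N1C
F3 | step 5 | aminal of the enantiomer: (1S,5S,6R)-5-{[(tert-butyldimethylsilyl)oxy]methyl}-6-[(4R,5R)-1,3-dimethyl-4,5-diphenylimidazolidin-2-yl]-4,6-dimethylcyclohex-3-en-1-yl acetate | CC(=O)O[C@H]1CC=C(C)[C@H](CO[Si](C)(C)C(C)(C)C)[C@]1(C)C1N(C)[C@H](c2ccccc2)[C@@H](c2ccccc2)N1C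
F4 | step 7 | (1R,5R,6R)-5-{[(tert-butyldimethylsilyl)oxy]methyl}-6-(1,3-dithiolan-2-yl)-4,6-dimethylcyclohex-3-en-1-yl acetate | CC(=O)O[C@@H]1CC=C(C)[C@@H](CO[Si](C)(C)C(C)(C)C)[C@@]1(C)C1SCCS1
F5 | step 9 | (1R,5R)-4,6,6-trimethyl-5-{[(trifluoromethylsulfonyl)oxy]methyl}cyclohex-3-en-1-yl acetate | CC(=O)O[C@@H]1CC=C(C)[C@@H](COS(=O)(=O)C(F)(F)F)C1(C)C
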